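Readings and results were computed for substances that don't exist; scatter was added.

Starting material is charged in a smaller amount, at 20 mM against 40.0 mM of coupling partner, and its balance holds in the readings. With target it sums to 100% in Sunday's run at 5.00 h and to 101% in Thursday's at 2.50 h. One decay number can therefore carry both species.

the same everywhere: free catalyst 0.40 mM
- Thursday's: starting material 20 mM; second substrate 40 mM; coupling partner 40 mM; the very flask that is asked about, followed so far
- Sunday's: starting material 10 mM; second substrate 40 mM; coupling partner 40 mM; run made earlier
- flask: starting material 20 mM; second substrate 40.0 mM; coupling partner 40.0 mM; time 5.0 h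

| run | time / h | target / % | starting material / % |
|---|---|---|---|
| Thursday's | 0.417 | 4 | 99 |
| Thursday's | 0.833 | 12 | 95 |
| Thursday's | 1.33 | 12 | 90 |
| Thursday's | 1.50 | 13 | 91 |
| Thursday's | 2.00 | 15 | 87 |
| Thursday's | 2.50 | 19 | 82 |
| Sunday's | 0.417 | 4 | 96 |
| Sunday's | 0.667 | 8 | 93 |
| Sunday's | 1.00 | 10 | 86 |
| Sunday's | 2.00 | 17 | 88 |
| Sunday's | 3.00 | 21 | 76 |
| Sunday's | 5.00 | 34 | 66 |

(standard deviation of a reading: 2 percentage points)

- a reading or a percentage of target counts all its forms, free or not

- amount of target in the flask at 5.0 h, in percent of the starting material charged
- amount of starting material in the flask at 5.0 h, in percent of the starting material charged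

Take the main step first, as pseudo-first-order decay of starting material. Sunday's last point gives 0.0831 h⁻¹ for k, the fractional rate constant: the logarithm of charge over remainder, divided by time. Thursday's last point reads 0.0794 h⁻¹ at twice the charge, so k is carried across to Thursday's flask, which is then reckoned to hold 66.0% starting material at 5.0 h.

Now add the use of coupling partner, one per target. By 5.0 h this is reckoned at 6.80 mM in Thursday's flask against 3.40 mM in Sunday's. Neither run varied the partner, so a rate proportional to it is an assumption. The mean partner is then 36.6 mM against 38.3 mM, which lowers k to 0.0794 h⁻¹. This reckoning adds no further process and stops at 32.8% target and 67.2% starting material.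

The forecast, from the same runs, gives 32% target (26% to 36%) and 68% starting material (63% to 74%). Its target stands lower than this reckoning's, on the ground that “Any product binding to catalyst, or depletion of second substrate or partner, would slow it”.

The flask gives 28.3% target and 71.2% starting material at 5.0 h, inside both forecast ranges.

    coupling partner + catalyst intermediate A → free catalyst + target (k = 0.0840 M⁻¹ s⁻¹)
    second substrate + free catalyst ⇌ catalyst intermediate B (K = 13.0 M⁻¹, k = 0.640 M⁻¹ s⁻¹)
    starting material + free catalyst ⇌ catalyst intermediate A (K = 37.0 M⁻¹, k = 1.30 M⁻¹ s⁻¹)
    coupling partner + catalyst intermediate B → free catalyst + second product (k = 0.130 M⁻¹ s⁻¹)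
    free catalyst + target ⇌ idle complex (K = 17.0 M⁻¹, k = 0.0230 M⁻¹ s⁻¹)

Coupling partner there stands at 69.4% of its charge: 12.2 mM gone, 5.66 mM to target, bound forms counted, and 6.60 mM to second product. The flask's own k is 0.0679 h⁻¹, lower than Sunday's 0.0831 h⁻¹. Scaled to a quarter of the catalyst, 0.0831 h⁻¹ leaves 90.1% starting material in a neighbour flask charged with 0.10 mM of free catalyst, and that neighbour holds 91.1%.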